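The plan breaks the C8–C12 bond of the five-membered ring (prostanoid numbering: C1 ester carbon, C9 ketone, C12 acetoxy carbon) and ties C12 back to C9. This leads to a 1-enynyl-2-siloxycyclobutanol. The feature used is the E-exocyclic C7=C8 alkene that sits between the C9 ketone and the oxygen-bearing quaternary C12. Gold(I) activation of the C7–C8 alkyne lets C12 slide from C9 to C8. In one operation the four-membered ring becomes the cyclopentanone, the ketone appears and the 7E-dienylidene ester chain is in place. C12 is set earlier by asymmetric decarboxylative allylation. Chlorine, the C10=C11 alkene and the acetate follow.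

Key step: step 9

Assumption: the facial sense of the PHOX-controlled allylation is taken to parallel that of 2-alkyl cyclic enolates, which calls for the (R)-ligand to reach the (S)-allyl ketone; if the first run shows the opposite sense, the (S)-ligand is used and nothing else changes.

Step 1
Reactants: 1 1,2-bis(trimethylsilyloxy)cyclobut-1-ene
Product: 3 1-(tert-butyldimethylsilyloxy)-2-(trimethylsilyloxy)cyclobut-1-ene, via lithium enolate 2 (not isolated)
Conditions: MeLi (1.0 equiv), THF, 0 °C to rt; then TBSCl, DMPU, −78 °C to rt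
Reagents that add atoms: tert-butyldimethylsilyl chloride, CC(C)(C)[Si](C)(C)Cl
Why: Methyllithium cleaves one Si–O bond of a trimethylsilyl enol ether to release the lithium enolate, the anionic mono-enolate resists a second cleavage, and O-silylation installs the robust silyl group before the stereocentre exists, so no silyl exchange through a racemisable free α-ketol is needed later.

Step 2
Reactants: 3 1-(tert-butyldimethylsilyloxy)-2-(trimethylsilyloxy)cyclobut-1-ene; 4 allyl chloroformate
Product: 6 allyl 2-(tert-butyldimethylsilyloxy)cyclobut-1-en-1-yl carbonate, via lithium enolate 5 (not isolated)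
Conditions: MeLi (1.0 equiv), THF, 0 °C to rt; then 4, −78 °C
Reagents that add atoms: none
Why: Methyllithium attacks the unhindered trimethylsilyl group far faster than the tert-butyldimethylsilyl group, and the fully substituted lithium enolate is acylated on oxygen by the hard chloroformate (enol carbonate formation from a regiodefined enolate).

Step 3
Reactants: 6 allyl 2-(tert-butyldimethylsilyloxy)cyclobut-1-en-1-yl carbonate
Product: 7 (S)-2-allyl-2-(tert-butyldimethylsilyloxy)cyclobutan-1-one
Conditions: Pd2(dba)3 (2.5 mol %), (R)-(CF3)3-t-BuPHOX (6 mol %), toluene, 20 °C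
Reagents that add atoms: none
Why: Pd(0) ionises the allyl carbonate, CO2 is lost and the siloxy enolate is allylated at the carbon bearing the silyloxy group inside the chiral Pd–PHOX sphere (decarboxylative asymmetric allylic alkylation, Tsuji–Trost type), so the ligand sets C12, while an O-to-O silyl shift in the symmetric enediolate is degenerate and therefore harmless.

Step 4
Reactants: 7 (S)-2-allyl-2-(tert-butyldimethylsilyloxy)cyclobutan-1-one; 8 1-heptene
Product: 9 (S)-2-(tert-butyldimethylsilyloxy)-2-[(Z)-oct-2-en-1-yl]cyclobutan-1-one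
Conditions: cyclometalated (adamantyl–NHC chelate) nitrato ruthenium Z-selective catalyst (2–5 mol %), 8 (5 equiv), THF, 35 °C, ethylene vented
Reagents that add atoms: none
Why: In Z-selective olefin cross-metathesis the chelated NHC forces both substituents of the side-bound ruthenacyclobutane away from the ligand, so the kinetic 14Z alkene is released, the excess of cheap 8 drives 7 to the cross product, and the ketone and silyl ether are spectators.

Step 5
Reactants: 10 methyl hex-5-ynoate
Product: 12 methyl (E)-6-iodohex-5-enoate, via alkenylzirconocene 11 (not isolated)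
Conditions: Cp2Zr(H)Cl (1.15 equiv), CH2Cl2, rt, dark; then I2, 0 °C
Reagents that add atoms: iodine, II
Why: Hydrozirconation adds Zr–H syn across the terminal alkyne with zirconium at the terminus much faster than it reduces the ester, and iodinolysis of the C–Zr bond with retention fixes the 5E geometry.

Step 6
Reactants: 12 methyl (E)-6-iodohex-5-enoate; 13 ethynyltrimethylsilane
Product: 14 methyl (E)-8-(trimethylsilyl)oct-5-en-7-ynoate
Conditions: PdCl2(PPh3)2 (2 mol %), CuI (4 mol %), Et3N, THF, rt
Reagents that add atoms: none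
Why: Sonogashira coupling of an alkenyl iodide runs at room temperature with retention of the alkene geometry, and the silyl cap prevents double coupling.

Step 7
Reactants: 14 methyl (E)-8-(trimethylsilyl)oct-5-en-7-ynoate
Product: 15 methyl (E)-oct-5-en-7-ynoate
Conditions: K2CO3 (0.2 equiv), MeOH, 0 °C
Reagents that add atoms: none
Why: Methoxide-catalysed protodesilylation of the alkynylsilane is fast, and any transesterification in methanol is degenerate for a methyl ester.

Step 8
Reactants: 9 (S)-2-(tert-butyldimethylsilyloxy)-2-[(Z)-oct-2-en-1-yl]cyclobutan-1-one; 15 methyl (E)-oct-5-en-7-ynoate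
Product: 18 methyl (5E)-8-{(2S)-2-(tert-butyldimethylsilyloxy)-1-hydroxy-2-[(Z)-oct-2-en-1-yl]cyclobutyl}oct-5-en-7-ynoate (both C9 carbinol epimers), via lithium acetylide 16 (not isolated), via cerium acetylide 17 (not isolated)
Conditions: 15 (1.3 equiv), LiHMDS (1.25 equiv), THF, −78 °C; anhydrous CeCl3 (1.3 equiv), −78 °C; then 9, −78 °C; AcOH/THF quench at −78 °C
Reagents that add atoms: none
Why: The enyne C–H is the most acidic and most accessible proton of 15, so the non-nucleophilic amide should form the acetylide without touching the ester, the non-basic cerium acetylide adds 1,2 to the strained electrophilic cyclobutanone instead of enolising it (organocerium carbonyl addition), the cold acidic quench forestalls O-to-O silyl migration, and the new C9 centre needs no control because step 9 destroys it.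

Step 9
Reactants: 18 methyl (5E)-8-{(2S)-2-(tert-butyldimethylsilyloxy)-1-hydroxy-2-[(Z)-oct-2-en-1-yl]cyclobutyl}oct-5-en-7-ynoate
Product: 19 methyl (5E,7E,12S,14Z)-12-(tert-butyldimethylsilyloxy)-9-oxoprosta-5,7,14-trienoate
Conditions: [(4-CF3C6H4)3P]AuCl (5 mol %), AgSbF6 (5 mol %), CH2Cl2, 4 Å MS, 0 °C to rt, dark
Reagents that add atoms: none
Why: The cationic gold(I) binds the C7–C8 alkyne of 18, the neighbouring strained C9–C12 σ bond shifts to C8 on the side opposite to the metal while the C9 hydroxyl turns into the protonated ketone, and this proton then cleaves the C7–Au bond of the vinylgold with retention. The closest known reaction type is the gold(I)-catalysed semipinacol-type ring expansion of 1-alkynylcyclobutanols to 2-alkylidenecyclopentanones, and because the alkyne here is internal and conjugated an electron-poor, strongly electrophilic triarylphosphine–gold cation is chosen. The five-membered ring is not closed by a cyclisation but arises by enlargement of the cyclobutane, C8 being inserted between C9 and C12, with relief of ring strain and C=O formation as the driving force. No stereocentre is created: C12 migrates with retention because it stays bonded on the same face throughout, both C9 epimers converge on one ketone, and the only new stereo-element, the 7E alkene, follows from the anti relation of migrating carbon and gold, which leaves C6 cis to C12 and H7 cis to the carbonyl. The step needs migration of C12 and not of C10, which the substrate secures because C12 is fully substituted and its oxygen lone pair stabilises the positive charge building up on the migrating carbon, whereas C10 is a plain methylene. It also needs the shift to outrun other nucleophiles at the activated alkyne: the silyl ether shuts off the C12 oxygen, and the migrating σ bond is held directly next to C8, which should favour it over the more remote C14=C15 alkene.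

Step 10
Reactants: 19 methyl (5E,7E,12S,14Z)-12-(tert-butyldimethylsilyloxy)-9-oxoprosta-5,7,14-trienoate
Product: 21 methyl (5E,7E,12R,14Z)-10-chloro-12-(tert-butyldimethylsilyloxy)-9-oxoprosta-5,7,14-trienoate (C10 epimers; the C12 descriptor changes only because C11 now outranks C13), via lithium enolate 20 (not isolated)
Conditions: LiHMDS (1.05 equiv), THF, −78 °C; then TsCl (1.1 equiv), −78 to −20 °C
Reagents that add atoms: p-toluenesulfonyl chloride, Cc1ccc(cc1)S(=O)(=O)Cl
Why: On the ring only C10 carries α-hydrogens (C8 has none), one equivalent of base leaves the less acidic ester alone, and the kinetic lithium enolate takes Cl+ from the sulfonyl chloride (enolate α-chlorination) at a temperature at which the three alkenes are inert, the C10 configuration being irrelevant.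

Step 11
Reactants: 21 methyl (5E,7E,12R,14Z)-10-chloro-12-(tert-butyldimethylsilyloxy)-9-oxoprosta-5,7,14-trienoate
Product: 25 methyl (5E,7E,12R,14Z)-10-chloro-12-(tert-butyldimethylsilyloxy)-9-oxoprosta-5,7,10,14-tetraenoate, via lithium chloroenolate 22 (not isolated), via chloro selenide 23 (not isolated), via selenoxide 24 (not isolated)
Conditions: LiHMDS (1.1 equiv), THF, −78 °C; PhSeCl (1.15 equiv), −78 °C; then AcOH, 30 % H2O2, 0 °C to rt, same flask
Reagents that add atoms: none
Why: The more acidic chloro ketone is re-enolised at C10 and selenenylated, and oxidation gives a selenoxide that eliminates syn towards C11, the only site with β-hydrogens (selenoxide elimination of an α-chloro-α-phenylseleno ketone to an α-chloroenone), while the acidic buffer keeps hydroperoxide anion away from the electrophilic dienone.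

Step 12
Reactants: 25 methyl (5E,7E,12R,14Z)-10-chloro-12-(tert-butyldimethylsilyloxy)-9-oxoprosta-5,7,10,14-tetraenoate
Product: 26 methyl (5E,7E,12R,14Z)-10-chloro-12-hydroxy-9-oxoprosta-5,7,10,14-tetraenoate
Conditions: HF·pyridine, pyridine, THF, 0 °C to rt (plastic vessel)
Reagents that add atoms: none
Why: Fluoride-driven Si–O cleavage in a mildly acidic medium spares the base-sensitive chlorodienone and the ester, ionisation at C12 is disfavoured by the conjugated carbonyl, and the C12–O bond is never broken, so the configuration holds.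

Step 13
Reactants: 26 methyl (5E,7E,12R,14Z)-10-chloro-12-hydroxy-9-oxoprosta-5,7,10,14-tetraenoate
Product: 27 methyl (5E,7E,12R,14Z)-12-acetoxy-10-chloro-9-oxoprosta-5,7,10,14-tetraenoate (target CNP0248978.2)
Conditions: Ac2O (5 equiv), DMAP (1 equiv), Et3N, CH2Cl2, rt
Reagents that add atoms: acetic anhydride, CC(=O)OC(C)=O
Why: DMAP-catalysed acyl transfer through the N-acetylpyridinium ion acetylates even hindered tertiary alcohols under near-neutral conditions and leaves the C12–O bond, and hence the stereocentre, untouched.

Compound list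
1 | 1,2-bis(trimethylsilyloxy)cyclobut-1-ene | C[Si](C)(C)OC1=C(O[Si](C)(C)C)CC1 | starting material
2 | lithium 2-(trimethylsilyloxy)cyclobut-1-en-1-olate | [Li]OC1=C(O[Si](C)(C)C)CC1 | intermediate
3 | 1-(tert-butyldimethylsilyloxy)-2-(trimethylsilyloxy)cyclobut-1-ene | CC(C)(C)[Si](C)(C)OC1=C(O[Si](C)(C)C)CC1 | intermediate
4 | allyl chloroformate | C=CCOC(Cl)=O | starting material
5 | lithium 2-(tert-butyldimethylsilyloxy)cyclobut-1-en-1-olate | [Li]OC1=C(O[Si](C)(C)C(C)(C)C)CC1 | intermediate
6 | allyl 2-(tert-butyldimethylsilyloxy)cyclobut-1-en-1-yl carbonate | C=CCOC(=O)OC1=C(O[Si](C)(C)C(C)(C)C)CC1 | intermediate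
7 | (S)-2-allyl-2-(tert-butyldimethylsilyloxy)cyclobutan-1-one | C=CC[C@@]1(O[Si](C)(C)C(C)(C)C)CCC1=O | intermediate
8 | 1-heptene | CCCCCC=C | starting material
9 | (S)-2-(tert-butyldimethylsilyloxy)-2-[(Z)-oct-2-en-1-yl]cyclobutan-1-one | CCCCC/C=C\C[C@@]1(O[Si](C)(C)C(C)(C)C)CCC1=O | intermediate
10 | methyl hex-5-ynoate | C#CCCCC(=O)OC | starting material
11 | chlorobis(cyclopentadienyl)[(E)-6-methoxy-6-oxohex-1-en-1-yl]zirconium | COC(=O)CCC/C=C/[Zr](Cl)(C1C=CC=C1)C1C=CC=C1 | intermediate
12 | methyl (E)-6-iodohex-5-enoate | I/C=C/CCCC(=O)OC | intermediate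
13 | ethynyltrimethylsilane | C#C[Si](C)(C)C | starting material
14 | methyl (E)-8-(trimethylsilyl)oct-5-en-7-ynoate | C[Si](C)(C)C#C/C=C/CCCC(=O)OC | intermediate
15 | methyl (E)-oct-5-en-7-ynoate | C#C/C=C/CCCC(=O)OC | intermediate
16 | lithium acetylide of 15 | [Li]C#C/C=C/CCCC(=O)OC | intermediate
17 | dichlorocerium acetylide of 15 | Cl[Ce](Cl)C#C/C=C/CCCC(=O)OC | intermediate
18 | methyl (5E)-8-{(2S)-2-(tert-butyldimethylsilyloxy)-1-hydroxy-2-[(Z)-oct-2-en-1-yl]cyclobutyl}oct-5-en-7-ynoate, both carbinol epimers | CCCCC/C=C\C[C@@]1(O[Si](C)(C)C(C)(C)C)CCC1(O)C#C/C=C/CCCC(=O)OC | intermediate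
19 | methyl (5E,7E,12S,14Z)-12-(tert-butyldimethylsilyloxy)-9-oxoprosta-5,7,14-trienoate | CCCCC/C=C\C[C@@]1(O[Si](C)(C)C(C)(C)C)CCC(=O)/C1=C/C=C/CCCC(=O)OC | intermediate
20 | C9,C10 lithium enolate of 19 | CCCCC/C=C\C[C@@]1(O[Si](C)(C)C(C)(C)C)CC=C(O[Li])/C1=C/C=C/CCCC(=O)OC | intermediate
21 | methyl (5E,7E,12R,14Z)-10-chloro-12-(tert-butyldimethylsilyloxy)-9-oxoprosta-5,7,14-trienoate, C10 epimers | CCCCC/C=C\C[C@@]1(O[Si](C)(C)C(C)(C)C)CC(Cl)C(=O)/C1=C/C=C/CCCC(=O)OC | intermediate
22 | C9,C10 lithium enolate of 21 | CCCCC/C=C\C[C@@]1(O[Si](C)(C)C(C)(C)C)CC(Cl)=C(O[Li])/C1=C/C=C/CCCC(=O)OC | intermediate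
23 | 10-chloro-10-(phenylselanyl) derivative of 19, C10 epimers | CCCCC/C=C\C[C@@]1(O[Si](C)(C)C(C)(C)C)CC(Cl)([Se]c2ccccc2)C(=O)/C1=C/C=C/CCCC(=O)OC | intermediate
24 | selenoxide of 23 | CCCCC/C=C\C[C@@]1(O[Si](C)(C)C(C)(C)C)CC(Cl)([Se](=O)c2ccccc2)C(=O)/C1=C/C=C/CCCC(=O)OC | intermediate
25 | methyl (5E,7E,12R,14Z)-10-chloro-12-(tert-butyldimethylsilyloxy)-9-oxoprosta-5,7,10,14-tetraenoate | CCCCC/C=C\C[C@@]1(O[Si](C)(C)C(C)(C)C)C=C(Cl)C(=O)/C1=C/C=C/CCCC(=O)OC | intermediate
26 | methyl (5E,7E,12R,14Z)-10-chloro-12-hydroxy-9-oxoprosta-5,7,10,14-tetraenoate | CCCCC/C=C\C[C@@]1(O)C=C(Cl)C(=O)/C1=C/C=C/CCCC(=O)OC | intermediate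
27 | methyl (5E,7E,12R,14Z)-12-acetoxy-10-chloro-9-oxoprosta-5,7,10,14-tetraenoate | CCCCC/C=C\C[C@@]1(OC(C)=O)C=C(Cl)C(=O)/C1=C/C=C/CCCC(=O)OC | target

Total step count: 13. Longest linear sequence: 10 steps (steps 1–4 and 8–13). The chain fragment (steps 5–7) joins at step 8.

Steps most likely to fail

Step 9.
- **Risk:** π-Activation of an internal, conjugated alkyne may be slow. Other events could then take over:
  - attack of the C14=C15 alkene on the gold-bound alkyne, an enyne cycloisomerisation that is feasible in the C9 epimer holding alkyne and octenyl chain cis;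
  - a 1,3-hydroxyl transposition;
  - a competing shift of C10;
  - later drift of the 7E geometry.
- **Fallback:** It sets out from 9 and rejoins at 19. It attaches the dienyl ester chain only after the ring has grown.
  - Ethynylmagnesium bromide (THF, −78 °C) should add to 9 to give (2S)-1-ethynyl-2-(tert-butyldimethylsilyloxy)-2-[(Z)-oct-2-en-1-yl]cyclobutan-1-ol F1.
  - NIS with catalytic AgNO3 in acetone should convert it into the 1-(iodoethynyl)cyclobutanol F2.
  - Gold(I) catalysis on this small, non-conjugated alkyne should deliver (S,E)-2-(iodomethylene)-3-(tert-butyldimethylsilyloxy)-3-[(Z)-oct-2-en-1-yl]cyclopentan-1-one F3, with iodine cis to C12 by the same anti rule.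
  - Palladium-catalysed alkenyl–alkenyl coupling of F3 with the alkenylzirconocene 11 made from 10 (Negishi type, Pd(PPh3)4, ZnCl2) proceeds with retention at both partners and gives 19.

Step 3.
- **Risk:** Facial discrimination on the small, flat four-membered siloxy enolate may be insufficient, or the enolate may be protonated before C–C bond formation.
- **Fallback:** It sets out from 6 and rejoins at 7. It replaces asymmetric catalysis by a reagent-controlled divergent resolution.
  - An achiral catalyst (Pd(PPh3)4, THF) should give racemic 2-allyl-2-(tert-butyldimethylsilyloxy)cyclobutan-1-one F4.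
  - Corey–Bakshi–Shibata reduction follows, with the (S)-methyl oxazaborolidine and catecholborane (toluene, −78 °C, conditions that spare the alkene). It delivers hydride to one carbonyl face whatever the configuration at C2.
  - The two ketone enantiomers therefore end as diastereomers, (1R,2S)-2-allyl-2-(tert-butyldimethylsilyloxy)cyclobutan-1-ol F5 and (1R,2R)-2-allyl-2-(tert-butyldimethylsilyloxy)cyclobutan-1-ol F6, which should separate on silica.
  - Dess–Martin oxidation of F5 returns 7.

Step 11.
- **Risk:** Selenenylation at the already substituted C10 may be sluggish, electrophilic selenium species may add to the alkenes, or the polyene may be oxidised during the peroxide stage.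
- **Fallback:** It sets out from 19 and rejoins at 25. It reverses the order and the polarity: unsaturation comes first, and chlorine then enters as chloride.
  - Trapping enolate 20 with TMSCl gives the C9,C10 trimethylsilyl enol ether of 19 F7.
  - Saegusa–Ito oxidation (Pd(OAc)2, MeCN) gives methyl (5E,7E,12R,14Z)-12-(tert-butyldimethylsilyloxy)-9-oxoprosta-5,7,10,14-tetraenoate F8.
  - Nucleophilic epoxidation of the endocyclic enone (t-BuOOH, DBU, CH2Cl2, 0 °C) gives its 10,11-epoxide F9.
  - Dry HCl in CHCl3 at 0 °C opens the epoxy ketone at C10 to the 10-chloro-11-hydroxy ketone F10, which loses water in the same medium to give 25.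
  - Premature loss of the silyl ether there would be harmless, since it leads on to 26.

Further compounds
F1 | step 9 | (2S)-1-ethynyl-2-(tert-butyldimethylsilyloxy)-2-[(Z)-oct-2-en-1-yl]cyclobutan-1-ol, both carbinol epimers | CCCCC/C=C\C[C@@]1(O[Si](C)(C)C(C)(C)C)CCC1(O)C#C
F2 | step 9 | (2S)-1-(iodoethynyl)-2-(tert-butyldimethylsilyloxy)-2-[(Z)-oct-2-en-1-yl]cyclobutan-1-ol, both carbinol epimers | CCCCC/C=C\C[C@@]1(O[Si](C)(C)C(C)(C)C)CCC1(O)C#CI
F3 | step 9 | (S,E)-2-(iodomethylene)-3-(tert-butyldimethylsilyloxy)-3-[(Z)-oct-2-en-1-yl]cyclopentan-1-one | CCCCC/C=C\C[C@@]1(O[Si](C)(C)C(C)(C)C)CCC(=O)/C1=C/I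
F4 | step 3 | racemic 2-allyl-2-(tert-butyldimethylsilyloxy)cyclobutan-1-one | C=CCC1(O[Si](C)(C)C(C)(C)C)CCC1=O
F5 | step 3 | (1R,2S)-2-allyl-2-(tert-butyldimethylsilyloxy)cyclobutan-1-ol | C=CC[C@@]1(O[Si](C)(C)C(C)(C)C)CC[C@H]1O
F6 | step 3 | (1R,2R)-2-allyl-2-(tert-butyldimethylsilyloxy)cyclobutan-1-ol | C=CC[C@]1(O[Si](C)(C)C(C)(C)C)CC[C@H]1O
F7 | step 11 | C9,C10 trimethylsilyl enol ether of 19 | CCCCC/C=C\C[C@@]1(O[Si](C)(C)C(C)(C)C)CC=C(O[Si](C)(C)C)/C1=C/C=C/CCCC(=O)OC
F8 | step 11 | methyl (5E,7E,12R,14Z)-12-(tert-butyldimethylsilyloxy)-9-oxoprosta-5,7,10,14-tetraenoate | CCCCC/C=C\C[C@@]1(O[Si](C)(C)C(C)(C)C)C=CC(=O)/C1=C/C=C/CCCC(=O)OC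
F9 | step 11 | 10,11-epoxide of F8 | CCCCC/C=C\C[C@@]1(O[Si](C)(C)C(C)(C)C)C2OC2C(=O)/C1=C/C=C/CCCC(=O)OC
F10 | step 11 | 10-chloro-11-hydroxy ketone from F9 | CCCCC/C=C\C[C@@]1(O[Si](C)(C)C(C)(C)C)C(O)C(Cl)C(=O)/C1=C/C=C/CCCC(=O)OC
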